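**Retrosynthetic overview**
1. The target is an 8,8''-linked biflavone (an acacetin unit joined to an apigenin unit). The last operations are dealkylation (two 5-methyl ethers, one 4'''-isopropyl ether) and opening of a temporary O7–Si(tBu)2–O7'' bridge.
2. Key disconnection C8–C8'': intramolecular Ullmann coupling of a silylene-bridged bis(8-iodoflavone). The enabling feature is the pair of hydroxyl oxygens on C7 and C7'', each on the ring carbon next to the carbons to be joined. One silicon atom ties them, so the coupling closes a seven-membered ring (C8, C7, O, Si, O, C7'', C8'') and can only pair the two different flavones at C8 and C8''.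
3. Both 8-iodoflavones come from one iodinated acetophenone (2) by polyanion aroylation and cyclodehydration, with 4-methoxybenzoyl chloride or 4-isopropoxybenzoyl chloride.
4. Ring order: rings A are bought with 1 and rings B with the acid chlorides; the two pyranone rings C are closed in steps 2 and 3; the temporary dioxasilepine ring is closed in step 5 and opened in step 6.

Key step: step 5

Assumption: the structure given fixes no configuration at the C8–C8'' axis, so the axis is formed without control of its sense (racemic material if the axis is configurationally stable).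

Step 1
Reactants: 1 2',4'-dihydroxy-6'-methoxyacetophenone
Product: 2 2',4'-dihydroxy-3'-iodo-6'-methoxyacetophenone
Conditions: I2 (0.4 equiv), HIO3 (0.2 equiv), EtOH–H2O, 35 °C
Reagents that add atoms: iodine, II; iodic acid, OI(=O)=O
Why: Electrophilic aromatic iodination with iodine/iodic acid should go to C3', the carbon between the two hydroxyl groups (as in the known 3-iodination of 2,4-dihydroxyacetophenone), because C5' is screened by the methyl of the 6'-methoxy group that the acetyl group turns toward it, and one equivalent of iodine limits double iodination.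

Step 2
Reactants: 2 2',4'-dihydroxy-3'-iodo-6'-methoxyacetophenone; 3 4-methoxybenzoyl chloride
Product: 5 7-hydroxy-8-iodo-5-methoxy-2-(4-methoxyphenyl)chromen-4-one, via diketone 4 (not isolated)
Conditions: LiN(SiMe3)2 (4.2 equiv), THF, −78 → −10 °C; 3, −78 °C → rt; aq. HCl; crude 4, H2SO4 (cat.), AcOH, 95 °C
Reagents that add atoms: none
Why: Baker–Venkataraman-type C-aroylation of the lithium polyanion (the ketone enolate carbon is its most nucleophilic site) gives the 1,3-diketone, and acid-catalysed cyclodehydration through the 2'-hydroxyl, the only hydroxyl ortho to the acyl group, closes pyranone ring C with iodine fixed at C8.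

Step 3
Reactants: 2 2',4'-dihydroxy-3'-iodo-6'-methoxyacetophenone; 6 4-isopropoxybenzoyl chloride
Product: 8 7-hydroxy-8-iodo-2-(4-isopropoxyphenyl)-5-methoxychromen-4-one, via diketone 7 (not isolated)
Conditions: LiN(SiMe3)2 (4.2 equiv), THF, −78 → −10 °C; 6, −78 °C → rt; aq. HCl; crude 7, H2SO4 (cat.), AcOH, 95 °C
Reagents that add atoms: none
Why: The same Baker–Venkataraman-type polyanion C-aroylation and acid-catalysed cyclodehydration should give the second 8-iodoflavone, the isopropyl aryl ether being stable to the base and to catalytic acid.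

Step 4
Reactants: 5 7-hydroxy-8-iodo-5-methoxy-2-(4-methoxyphenyl)chromen-4-one; 8 7-hydroxy-8-iodo-2-(4-isopropoxyphenyl)-5-methoxychromen-4-one
Product: 10 di-tert-butylsilanediyl bis-ether joining O7 of flavone 5 to O7 of flavone 8, via silyl triflate 9 (not isolated)
Conditions: 5, tBu2Si(OTf)2 (1.0 equiv), Et3N, CH2Cl2–DMF, −78 → 0 °C; then 8, Et3N, DMAP (cat.), 50 °C
Reagents that add atoms: di-tert-butylsilyl bis(trifluoromethanesulfonate), CC(C)(C)[Si](OS(=O)(=O)C(F)(F)F)(OS(=O)(=O)C(F)(F)F)C(C)(C)C
Why: Stepwise nucleophilic substitution at silicon (silyl ether formation) should give the unsymmetrical bis(aryloxy)silane, because the first triflate of the bulky bis(triflate) is displaced at low temperature by the acidic 7-hydroxyl of 5 and the far less reactive monotriflate 9 only on warming with the phenoxide of 8, the 5-methoxy groups leaving no other hydroxyl.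

Step 5
Reactants: 10 di-tert-butylsilanediyl bis-ether joining O7 of flavone 5 to O7 of flavone 8
Product: 11 silylene-bridged 8,8''-biflavone (4'-methoxy and 4'''-isopropoxy units, 5,5''-dimethoxy, O7 and O7'' held in a dibenzo[d,f][1,3,2]dioxasilepine ring with Si(tBu)2)
Conditions: Cu powder (activated, 10 equiv), DMF (0.01 M), 130 °C, Ar
Reagents that add atoms: none
Why: Activated zerovalent copper inserts into one C8–I bond to give an arylcopper species (monovalent copper) that the O–Si–O bridge holds beside the second C8''–I bond, whose oxidative addition gives a diaryl trivalent-copper intermediate; reductive elimination then forms the C8–C8'' bond with loss of CuI. The closest known reaction type is the classical Ullmann biaryl coupling in its tether-directed intramolecular form, and Ullmann coupling of 8-iodoflavones to 8,8''-biflavones is known. The ring closed is the seven-membered dibenzo[d,f][1,3,2]dioxasilepine (C8, C7, O, Si, O, C7'', C8''), formed by aryl–aryl reductive elimination from an eight-membered cupracycle. No stereocentre is created, and the new axis is formed without control of its sense. The step needs cross-selectivity (4'-methoxy unit with 4'''-isopropoxy unit) and 8,8''-regiochemistry; the first is secured by both aryl iodides sitting in one molecule under dilution, the second by the iodine atoms fixed at C8 and C8'' since step 1. Dry, degassed solvent should keep down the competing replacement of iodine by hydrogen.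

Step 6
Reactants: 11 silylene-bridged 8,8''-biflavone
Product: 12 7,7''-dihydroxy-4'''-isopropoxy-4',5,5''-trimethoxy-8,8''-biflavone
Conditions: HF·pyridine, THF–pyridine, 0 °C → rt
Reagents that add atoms: none
Why: Fluoride-mediated Si–O cleavage (desilylation), driven by Si–F bond formation, should open the dioxasilepine ring and free both 7-hydroxyl groups, while aryl ethers and the pyranone rings are inert to HF·pyridine.

Step 7
Reactants: 12 7,7''-dihydroxy-4'''-isopropoxy-4',5,5''-trimethoxy-8,8''-biflavone
Product: 13 5,5'',7,7'',4'''-pentahydroxy-4'-methoxy-8,8''-biflavone (CNP0322111.0)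
Conditions: BCl3 (10 equiv), CH2Cl2, −20 °C → rt; then MeOH–H2O
Reagents that add atoms: none
Why: Lewis acid ether cleavage with BCl3 should remove the 5- and 5''-methyl groups through chelation of boron between the ether oxygen and the C4 carbonyl and the isopropyl group through its secondary alkyl–oxygen bond, while the non-chelated 4'-methyl ether is of the kind that BCl3 leaves intact.

**Compound list**
1 | 2',4'-dihydroxy-6'-methoxyacetophenone | CC(=O)c1c(O)cc(O)cc1OC | starting material
2 | 2',4'-dihydroxy-3'-iodo-6'-methoxyacetophenone | CC(=O)c1c(O)c(I)c(O)cc1OC | intermediate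
3 | 4-methoxybenzoyl chloride | COc1ccc(C(=O)Cl)cc1 | starting material
4 | 1-(2,4-dihydroxy-3-iodo-6-methoxyphenyl)-3-(4-methoxyphenyl)propane-1,3-dione | COc1ccc(C(=O)CC(=O)c2c(O)c(I)c(O)cc2OC)cc1 | intermediate
5 | 7-hydroxy-8-iodo-5-methoxy-2-(4-methoxyphenyl)chromen-4-one | COc1ccc(-c2cc(=O)c3c(OC)cc(O)c(I)c3o2)cc1 | intermediate
6 | 4-isopropoxybenzoyl chloride | CC(C)Oc1ccc(C(=O)Cl)cc1 | starting material
7 | 1-(2,4-dihydroxy-3-iodo-6-methoxyphenyl)-3-(4-isopropoxyphenyl)propane-1,3-dione | CC(C)Oc1ccc(C(=O)CC(=O)c2c(O)c(I)c(O)cc2OC)cc1 | intermediate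
8 | 7-hydroxy-8-iodo-2-(4-isopropoxyphenyl)-5-methoxychromen-4-one | CC(C)Oc1ccc(-c2cc(=O)c3c(OC)cc(O)c(I)c3o2)cc1 | intermediate
9 | di-tert-butyl{[8-iodo-5-methoxy-2-(4-methoxyphenyl)-4-oxochromen-7-yl]oxy}silyl trifluoromethanesulfonate | COc1ccc(-c2cc(=O)c3c(OC)cc(O[Si](OS(=O)(=O)C(F)(F)F)(C(C)(C)C)C(C)(C)C)c(I)c3o2)cc1 | intermediate
10 | di-tert-butylsilanediyl bis-ether joining O7 of flavone 5 to O7 of flavone 8 | COc1ccc(-c2cc(=O)c3c(OC)cc(O[Si](Oc4cc(OC)c5c(=O)cc(-c6ccc(OC(C)C)cc6)oc5c4I)(C(C)(C)C)C(C)(C)C)c(I)c3o2)cc1 | intermediate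
11 | silylene-bridged 8,8''-biflavone (O7–Si(tBu)2–O7'' in a seven-membered dioxasilepine ring) | COc1ccc(-c2cc(=O)c3c(OC)cc4O[Si](C(C)(C)C)(C(C)(C)C)Oc5cc(OC)c6c(=O)cc(-c7ccc(OC(C)C)cc7)oc6c5-c4c3o2)cc1 | intermediate
12 | 7,7''-dihydroxy-4'''-isopropoxy-4',5,5''-trimethoxy-8,8''-biflavone | COc1ccc(-c2cc(=O)c3c(OC)cc(O)c(-c4c(O)cc(OC)c5c(=O)cc(-c6ccc(OC(C)C)cc6)oc45)c3o2)cc1 | intermediate
13 | 5,5'',7,7'',4'''-pentahydroxy-4'-methoxy-8,8''-biflavone (CNP0322111.0) | COc1ccc(-c2cc(=O)c3c(O)cc(O)c(-c4c(O)cc(O)c5c(=O)cc(-c6ccc(O)cc6)oc45)c3o2)cc1 | target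

Total step count: 7. Longest linear sequence: 6 steps (1 → 2 → 5 → 10 → 11 → 12 → 13; step 3 is the parallel branch).

**Steps most likely to fail**

Step 5. The aryl–aryl bond at the tetra-ortho-oxygenated axis may form too slowly, so that replacement of iodine by hydrogen or thermal loss of the silylene bridge takes over. The fallback is a bridge-free Suzuki–Miyaura union that sets out from 5 and 8 and comes back at 13. Compounds 5 and 8 are each O-alkylated (2-bromopropane, K2CO3, DMF, 60 °C) to give 8-iodo-7-isopropoxy-5-methoxy-2-(4-methoxyphenyl)chromen-4-one F1 and 8-iodo-7-isopropoxy-2-(4-isopropoxyphenyl)-5-methoxychromen-4-one F2. Miyaura borylation of F2 (B2pin2, PdCl2(dppf), KOAc, dioxane, 90 °C) should give the 8-pinacolboronate of the 7-isopropoxy-2-(4-isopropoxyphenyl)-5-methoxychromen-4-one F3. Suzuki–Miyaura coupling of F1 with F3 (Pd2(dba)3, SPhos, K3PO4, toluene–H2O, 100 °C) should give 7,7'',4'''-triisopropoxy-4',5,5''-trimethoxy-8,8''-biflavone F4. BCl3 under the conditions of step 7 then cleaves the two 5-methyl ethers and the three isopropyl ethers and returns to 13.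

Step 4. The first phenol may displace both triflates (symmetrical bis-ether), or the second displacement may stall at the crowded silicon. The fallback uses a less crowded bridge put on through a chlorosilane made with excess reagent; it sets out from 5 and comes back at 12. Compound 5 with excess iPr2SiCl2 (5 equiv, Et3N, CH2Cl2, 0 °C), followed by removal of the excess in vacuum, should give chloro(diisopropyl){[8-iodo-5-methoxy-2-(4-methoxyphenyl)-4-oxochromen-7-yl]oxy}silane F5. With 8 (Et3N, DMAP, DMF, rt) this gives the diisopropylsilanediyl bis-ether joining O7 of flavone 5 to O7 of flavone 8 F6. Ullmann coupling under the conditions of step 5 gives the diisopropylsilylene-bridged 8,8''-biflavone F7, and HF·pyridine as in step 6 returns to 12.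

Step 1. Iodination may take place at C5' in place of C3', or twice, which would carry a 6-iodo pattern forward. The fallback introduces iodine at the flavone stage; it sets out from 1 and comes back at 5 and 8. Compound 1 is aroylated and cyclodehydrated under the conditions of steps 2 and 3. With 3 this goes through 1-(2,4-dihydroxy-6-methoxyphenyl)-3-(4-methoxyphenyl)propane-1,3-dione F8 to 7-hydroxy-5-methoxy-2-(4-methoxyphenyl)chromen-4-one F9. With 6 it goes through 1-(2,4-dihydroxy-6-methoxyphenyl)-3-(4-isopropoxyphenyl)propane-1,3-dione F10 to 7-hydroxy-2-(4-isopropoxyphenyl)-5-methoxychromen-4-one F11. NIS (1 equiv, DMF, 0 °C) should then iodinate F9 and F11 at C8, the position that 5-O-alkylated 5,7-dioxygenated flavones offer to electrophiles, and give 5 and 8.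

**Further compounds**
F1 | step 5 | 8-iodo-7-isopropoxy-5-methoxy-2-(4-methoxyphenyl)chromen-4-one | COc1ccc(-c2cc(=O)c3c(OC)cc(OC(C)C)c(I)c3o2)cc1
F2 | step 5 | 8-iodo-7-isopropoxy-2-(4-isopropoxyphenyl)-5-methoxychromen-4-one | CC(C)Oc1ccc(-c2cc(=O)c3c(OC)cc(OC(C)C)c(I)c3o2)cc1
F3 | step 5 | 7-isopropoxy-2-(4-isopropoxyphenyl)-5-methoxy-8-(4,4,5,5-tetramethyl-1,3,2-dioxaborolan-2-yl)chromen-4-one | CC(C)Oc1ccc(-c2cc(=O)c3c(OC)cc(OC(C)C)c(B4OC(C)(C)C(C)(C)O4)c3o2)cc1
F4 | step 5 | 7,7'',4'''-triisopropoxy-4',5,5''-trimethoxy-8,8''-biflavone | COc1ccc(-c2cc(=O)c3c(OC)cc(OC(C)C)c(-c4c(OC(C)C)cc(OC)c5c(=O)cc(-c6ccc(OC(C)C)cc6)oc45)c3o2)cc1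
F5 | step 4 | chloro(diisopropyl){[8-iodo-5-methoxy-2-(4-methoxyphenyl)-4-oxochromen-7-yl]oxy}silane | COc1ccc(-c2cc(=O)c3c(OC)cc(O[Si](Cl)(C(C)C)C(C)C)c(I)c3o2)cc1
F6 | step 4 | diisopropylsilanediyl bis-ether joining O7 of flavone 5 to O7 of flavone 8 | COc1ccc(-c2cc(=O)c3c(OC)cc(O[Si](Oc4cc(OC)c5c(=O)cc(-c6ccc(OC(C)C)cc6)oc5c4I)(C(C)C)C(C)C)c(I)c3o2)cc1
F7 | step 4 | diisopropylsilylene-bridged 8,8''-biflavone | COc1ccc(-c2cc(=O)c3c(OC)cc4O[Si](C(C)C)(C(C)C)Oc5cc(OC)c6c(=O)cc(-c7ccc(OC(C)C)cc7)oc6c5-c4c3o2)cc1
F8 | step 1 | 1-(2,4-dihydroxy-6-methoxyphenyl)-3-(4-methoxyphenyl)propane-1,3-dione | COc1ccc(C(=O)CC(=O)c2c(O)cc(O)cc2OC)cc1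
F9 | step 1 | 7-hydroxy-5-methoxy-2-(4-methoxyphenyl)chromen-4-one | COc1ccc(-c2cc(=O)c3c(OC)cc(O)cc3o2)cc1
F10 | step 1 | 1-(2,4-dihydroxy-6-methoxyphenyl)-3-(4-isopropoxyphenyl)propane-1,3-dione | CC(C)Oc1ccc(C(=O)CC(=O)c2c(O)cc(O)cc2OC)cc1
F11 | step 1 | 7-hydroxy-2-(4-isopropoxyphenyl)-5-methoxychromen-4-one | CC(C)Oc1ccc(-c2cc(=O)c3c(OC)cc(O)cc3o2)cc1
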